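Readings and results stem from a simulated flask with made-up constants; noise was put on by code.

in all of them: substrate 0.10 M

|  | precatalyst | remark | time |
|---|---|---|---|
| birch | 0.12 mM | run made earlier |  |
| cedar | 0.46 mM | run made earlier |  |
| Monday's | 0.10 mM |  | 30 min |
| Saturday's | 0.30 mM |  | 30 min |

| run | time / min | target / % | substrate / % |
|---|---|---|---|
| birch | 2.50 | 3.4 | 96.5 |
| birch | 6.00 | 14.2 | 84.2 |
| birch | 12.0 | 39.4 | 57.6 |
| birch | 30.0 | 84.0 | 6.6 |
| cedar | 2.50 | 11.5 | 87.8 |
| cedar | 6.00 | 48.1 | 50.1 |
| cedar | 12.0 | 92.0 | 4.6 |
| cedar | 30.0 | 88.8 | 0 |

(each reading ± 0.3 percentage points)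
1. which of the two there is more of at the end, Monday's (over-reaction product / target)
2. which of the two there is more of at the end, Saturday's (over-reaction product / target)
3. target at the end, in percent of the substrate charged, Monday's
4. target at the end, in percent of the substrate charged, Saturday's

1. At early times the flasks kept step with their precatalyst: at 2.50 min, cedar's target was 3.38 times birch's, on 3.83 times the charge. I therefore summed up birch's late decay of substrate by one average first-order constant, r = 0.120 min⁻¹, taken between 12.0 min and 30.0 min, and scaled it with the precatalyst charged.

2. In cedar, target plus substrate fell from 96.6% to 88.8% between 12.0 min and 30.0 min. That gave me the leak constant λ, the fraction of that sum lost per minute: 0.00468 min⁻¹.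

3. Target (T) stops rising where feed meets leak, r·S = λ·T, so the crossing lies at a substrate level S× = λT/r.

4. The decision was about the stopping time. For Monday's flask I reckoned S× = 3.92% and substrate of 10.4% at 30 min. Monday's would still be gaining, since substrate stood above the crossing, so I kept the full time. For Saturday's flask I reckoned S× = 1.38% and substrate of 0.112%, which is less than S×. Saturday's would already be past its peak, so more time would buy no target.

The forecast gave 80% (76.5% to 83%) for Monday's and 89.5% (88% to 91%) for Saturday's, with target ahead in both. It called the loss “a slow, nearly catalyst-independent leak”, whereas my leak scales with target.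

The flasks gave 78.8% and 89.4%, with target ahead in both.

    substrate + free catalyst → catalyst intermediate (k = 1550 L mol⁻¹ min⁻¹)
    catalyst intermediate → free catalyst + target (k = 74.7 min⁻¹)
    precatalyst → free catalyst (k = 0.184 min⁻¹)
    target → over-reaction product (k = 0.00418 min⁻¹)
    2 substrate → homo dimer (k = 0.0183 L mol⁻¹ min⁻¹)

In Saturday's flask, precatalyst was still feeding free catalyst at 15.0 min, with 6.33% of it left, while substrate had fallen to 6.46%. By 30.0 min substrate was down to 0.00802%, and target was being made at 0.0101 of the rate at which it was used up. Applied to Saturday's sum at 15.0 min, λ gives 88.6% at 30.0 min. Applied to Monday's sum at 30.0 min, it gives 25.7% at 300 min, where Monday's flask held 29.5% target.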